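(The rate constants come from no measurement; what happens was integrated by code.)

The flask cannot hold its dissolved gas at saturation: at that level the transfer from the gas phase is zero while decomposition still runs.

    gas phase ⇌ dissolved gas, rate k1*(csat - [dissolved gas]) (k1 = 0.0605 /s, csat = 91 mM)
    substrate + dissolved gas ⇌ target (K2 = 24 /M, k2 = 0.131 /M/s)
    target ⇌ isomer of the product (K3 = 2.8, k3 = 0.0131 /s)
    dissolved gas → decomposed reagent (k4 = 0.0518 /s)

substrate 0.15 M; gas phase 91 mM (held); time 1.0 min

- Friday's: doubling the saturation concentration of gas phase, all else as stated
- Monday's: doubling the transfer coefficient of step 1, all else as stated

- at the start none of the gas is dissolved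
- run time (flask): 1.0 min

- the target standing at 1.0 min, as a percentage of the substrate charged
- concentration of dissolved gas in solution at 30 s, in percent of saturation
- the change that raises the amount of target at 1.0 min, in percent of the substrate charged most ("none" if none brings more than 2 percentage points) (Friday's / Monday's / none)
- amount of target at 1.0 min, in percent of the substrate charged, after Friday's

A hand reckoning freezes the substrate at its charge, which makes uptake of dissolved gas pseudo-first-order with coefficient 0.0197 /s. Setting transfer equal to decomposition plus uptake gives φ, the transfer coefficient divided by the sum of the transfer coefficient, the decomposition constant and the uptake coefficient: 45.9%. This φ, the saturation fraction, is the share of saturation at which dissolved gas stands when those rates balance. The reciprocal of the sum is the approach time τ, 7.58 s, shorter than the run, so the reckoned level at 30 s is 45.0%.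

One number is not enough for the target. The fraction φ gives the forward coefficient kf, 0.00547 /s, but target also returns at kb, 0.00546 /s, and isomerises at 0.0131 /s. These three sum to κ, 0.0240 /s. Counting substrate as charge less target, with the isomer of the product set aside in that count, the reckoned target approaches kf/κ at rate κ with the clock starting at τ, and stands at 16.3%. Friday's leaves φ unchanged and doubles kf, giving 29.2%, a gain of 13 percentage points. Monday's lifts φ to 62.9% and gives 21.9%, a gain of 5.6 points. Friday's gain is larger, so this reckoning chooses Friday's.

The forecast gives 16.2% of target, and 28.5% of target after Friday's, its choice, on the ground: “Doubling saturation doubles the dissolved gas”. For dissolved gas at 30 s it gives 46.7% of saturation, higher than the 45.0% reckoned here.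

The simulation gives 16.6% of target, and 29.0% of target after Friday's. Dissolved gas stands at 46.0% of saturation at 30 s. The choice is Friday's, worth 12 points against 5.4 points for Monday's. At 1.00 min this flask makes dissolved gas 1.01 times as fast as it uses it up, each step taken net. The neighbouring flask with 0.38 M of substrate has a saturation fraction of 37.3%, a reckoned plateau of 0.0340 M and a reckoned target of 13.7%. At 1.00 min that flask reads 0.0377 M of dissolved gas and 14.5% of target.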